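(The data come from a simulation with constants of no real substance, and the scatter is random.)

At early times the added E does nothing that the readings can see: the red run less its 60.0 mM of E reads 37.1 mM at 1.9 h, and the green run reads 36.7 mM. Over that same interval, the teal run, with half of the L of the green run, has an apparent constant 0.0939 h⁻¹ against 0.192 h⁻¹ in the green run, so the reckoning here takes the order in L as 1.03, and Q reacts by a pseudo-first-order route while L stands fixed.

| setting | green | teal | red | ochre |
|---|---|---|---|---|
| Q | 120 mM | 120 mM | 120 mM | 600 mM |
| L | 12.0 mM | 6.00 mM | 12.0 mM | 12.0 mM |
| E |  |  | 60.0 mM |  |
| time |  |  |  | 13 h |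

- green run (time / h: [E] / mM): 1.9: 36.7; 3.7: 61.6; 5.6: 77.7; 7.4: 88.1; 9.3: 96.1; 11: 100.6; 13: 104.3
- teal run (time / h: [E] / mM): 1.9: 19.6; 3.7: 37.0; 5.6: 49.3; 7.4: 58.9; 9.3: 67.5; 11: 74.1; 13: 81.2
- red run (time / h: [E] / mM): 1.9: 97.1; 3.7: 122.2; 5.6: 138.4; 7.4: 148.1; 9.3: 156.4; 11: 161.2; 13: 164.5

(each reading ± 0.6 mM)

- Overall: Q -> E, with L as catalyst.
- Constant volume, constant temperature.
- An order is taken over about fifteen percent of the charge, up and down.

* reaction order in [L] at the outset, round the charge of the green run, defined at two percent of the Q turned into E
* E in the ochre run at 13 h, as a share of the Q charged
* which of these the readings show (a little impurity takes part of the catalyst at once / the product binds the substrate / two substrates go astray together / the product speeds the reaction)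

The balance of Q, the limiting reagent, has a second outlet, since the last slope of the green run, 1.85 mM h⁻¹, points to a final E of about 93.4 % of the charge, a reading with a wide margin. Take the loss ratio, the rate at which Q is lost over the rate at which E forms at the charge, and take the loss as second order in Q, so that the ratio rises with the Q charged and falls with the L charged. The ratio sinks with Q during a run, so the share lost is about half of its starting value, which gives 0.132 for the green run.

The ochre flask has a ratio of 0.660. With no loss, its E at 13 h is 91.8 % of the charge. With the ratio held at its starting value all the way, so that the two outlets of Q stay in proportion, E in the ochre flask at 13 h is 59.3 % of the charge. The real flask lies between them, as its ratio starts at full strength and sinks with Q, and integrating the balance gives 71.7 %, which is less than the no-loss case.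

The forecast gives order 1, 70 % and two substrates go astray together, with a ratio of 0.775 and the words “A loss second order in Q and independent of L fits”, and its share stands below the reckoning here.

    L + Q → E + L (17.03 M⁻¹ h⁻¹)
    2 Q → Zo (0.1224 M⁻¹ h⁻¹)

The ochre flask gives 71.2 %, with order 1.0 in L and two substrates go astray together. The fit in which the product decays leaves a residual of 2.3 in units of the scatter and forecasts 88.6 %. Carried to the teal run, the ratio comes to 0.264, the no-loss share at 13 h is 71.3 %, and the balance gives 65.3 % of the charge as E, against a reading of 67.7 %.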